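## Retrosynthetic overview

- Target ⇐ MOM removal ⇐ C3'-prenylation by directed ortho-metalation between 2'-OMOM and 4'-OMe ⇐ (3R)-isoflavan core ⇐ Ir-catalysed asymmetric hydrogenation of an isoflav-3-ene (sets C3).
- Isoflav-3-ene ⇐ one-carbon ring expansion: the pyran ring (O1, C2, C3, C4, C4a, C8a) arises from the furan ring of a 4,6-dioxygenated benzofuran. An aryl chlorocarbene inserts the future C3, with the whole B ring attached, between furan C2 and C3 (chlorocyclopropane → isoflavylium salt → hydride).
- Enabling feature: the furan C2=C3 enol-ether bond is flanked by the O1 lone pair (stabilises cation at C2) and by OMe/OBn ortho and para to C3a (stabilise cation at C3), so the chlorocyclopropane opens to an aromatic benzopyrylium ion.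
- Fragments: the benzofuran from 4,6-dihydroxybenzofuran-3(2H)-one (3 steps); the aryl chlorodiazirine from 2-hydroxy-4-methoxybenzonitrile (3 steps).
- Ring order: both benzene rings are bought; the furan ring is present from the start and is expanded to the pyran ring in the key step; no other ring is formed.

Key step: step 7

Assumption: the target is the 3R enantiomer (CIP order C2 > C1' > C4 > H); both antipodes of the Ir ligand are available, and the one that gives 3R is to be fixed on a model isoflavene.

## Route

Step 1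
Reactants: 1 4,6-dihydroxy-1-benzofuran-3(2H)-one
Product: 2 6-(benzyloxy)-4-hydroxy-1-benzofuran-3(2H)-one
Conditions: BnBr (1.05 equiv), K2CO3 (1.1 equiv), DMF, rt
Reagents that add atoms: benzyl bromide, BrCc1ccccc1
Why: Williamson etherification; the 4-OH is hydrogen-bonded to the C3 carbonyl and peri-hindered, so the free, more acidic 6-OH (para to the carbonyl) should be alkylated selectively with one equivalent of base.

Step 2
Reactants: 2 6-(benzyloxy)-4-hydroxy-1-benzofuran-3(2H)-one
Product: 3 6-(benzyloxy)-4-methoxy-1-benzofuran-3(2H)-one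
Conditions: MeI (3 equiv), K2CO3 (2 equiv), DMF, 40 °C
Reagents that add atoms: iodomethane, CI
Why: Williamson O-methylation of the remaining chelated phenol under forcing carbonate conditions, as is routine for 4,6-dialkoxybenzofuran-3(2H)-ones.

Step 3
Reactants: 3 6-(benzyloxy)-4-methoxy-1-benzofuran-3(2H)-one
Product: 5 6-(benzyloxy)-4-methoxy-1-benzofuran, via alcohol 4 (not isolated)
Conditions: NaBH4, THF/MeOH, 0 °C → rt; then 1 M aq. HCl, rt
Reagents that add atoms: none
Why: Hydride reduction of the aryl ketone to the benzylic alcohol, then acid-catalysed E1 dehydration (cation stabilised by the 4-OMe/6-OBn donors) driven by aromatisation to the benzofuran.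

Step 4
Reactants: 6 2-hydroxy-4-methoxybenzonitrile
Product: 7 4-methoxy-2-(methoxymethoxy)benzonitrile
Conditions: MOMCl, i-Pr2NEt, CH2Cl2, 0 °C → rt
Reagents that add atoms: chloromethyl methyl ether, COCCl
Why: Base-mediated O-alkylation of the phenol; MOM is chosen because it later directs ortho-lithiation to C3'.

Step 5
Reactants: 7 4-methoxy-2-(methoxymethoxy)benzonitrile
Product: 9 4-methoxy-2-(methoxymethoxy)benzamidinium chloride, via lithium amidinate 8 (not isolated)
Conditions: LiHMDS, THF, 0 °C → rt; then MeOH, 0 °C; HCl (2.0 equiv, 2 M in Et2O), 0 °C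
Reagents that add atoms: lithium bis(trimethylsilyl)amide, [Li]N([Si](C)(C)C)[Si](C)(C)C; hydrogen chloride, Cl
Why: Addition of the silylamide to the nitrile gives the N-silylated amidinate, which methanol desilylates; a stoichiometric amount of HCl is taken up by the strongly basic amidine, so the MOM ether should not see free acid.

Step 6
Reactants: 9 4-methoxy-2-(methoxymethoxy)benzamidinium chloride
Product: 10 3-chloro-3-[4-methoxy-2-(methoxymethoxy)phenyl]-3H-diazirine
Conditions: aq. NaOCl, LiCl, DMSO, 0 °C → rt; pentane extraction; kept cold and dark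
Reagents that add atoms: sodium hypochlorite, [Na+].[O-]Cl; lithium chloride, [Li+].[Cl-]
Why: Graham oxidation: N-chlorination of the amidine, N–N ring closure and chloride transfer to carbon should give the 3-aryl-3-chlorodiazirine.

Step 7
Reactants: 5 6-(benzyloxy)-4-methoxy-1-benzofuran; 10 3-chloro-3-[4-methoxy-2-(methoxymethoxy)phenyl]-3H-diazirine
Product: 13 7-(benzyloxy)-5-methoxy-3-[4-methoxy-2-(methoxymethoxy)phenyl]-2H-chromene, via chlorocyclopropane 11 (not isolated), via isoflavylium chloride 12 (not isolated)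
Conditions: 10 (1.5 equiv, in portions), Na2CO3 (acid scavenger), MeCN (0.5 M in 5), 45 °C, dark, until N2 evolution stops; then NaBH4, MeOH, −20 → 0 °C
Reagents that add atoms: none
Why: Proposed new method: Thermolysis of 10 (loss of N2) gives the aryl chlorocarbene, which adds in a concerted [2+1] fashion to the furan C2=C3 enol-ether bond of 5 (cyclopropane 11); ionisation of C–Cl with disrotatory opening of the shared C2–C3 bond, pushed by the O1 lone pair at C2 and by the OMe/OBn groups ortho and para to C3a at C3, then expands the five-membered furan ring to the six-membered pyrylium ring of 12, the carbene carbon becoming C3 with the B ring already on it, and borohydride adds to C2 of 12 to give 13. The closest known reaction types are the Ciamician–Dennstedt-type carbon-atom insertion of aryl chlorodiazirines into indoles and pyrroles and the dihalocarbene ring expansion of benzofurans and indenes; an aryl chlorocarbene on a benzofuran with reductive quench of the benzopyrylium salt is the untested combination. Ring closure: only the transient three-membered ring is closed, by cheletropic [2+1] addition, while the pyran ring is formed by cyclopropyl-to-allyl cation ring expansion of the furan, not by cyclisation. No stereocentre is kept: the cyclopropane stereocentres of 11 vanish on opening (the endo chloride opens in concert, the exo chloride after ionisation to the cyclopropyl cation stabilised by the 2,4-dioxygenated aryl group), and C3 is set in step 8. The step needs chemoselective carbene addition to C2=C3 instead of insertion into the MOM C–H bonds of its own ortho substituent or attack on the benzo ring, which the nucleophilic enol-ether bond and a high concentration of 5 should secure, and hydride attack at C2 instead of C4, which is favoured because C2 is the unhindered oxocarbenium carbon, C4 lies peri to the 5-OMe group and the 2H-isomer is the conjugated one.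

Step 8
Reactants: 13 7-(benzyloxy)-5-methoxy-3-[4-methoxy-2-(methoxymethoxy)phenyl]-2H-chromene
Product: 14 (3R)-7-(benzyloxy)-5-methoxy-3-[4-methoxy-2-(methoxymethoxy)phenyl]chromane
Conditions: [Ir(cod)(L*)]BArF (2 mol %, L* = tBu-PHOX-type P,N ligand, antipode giving 3R), H2 (50 bar), CH2Cl2, rt
Reagents that add atoms: none
Why: Iridium–P,N-catalysed asymmetric hydrogenation of an unfunctionalised trisubstituted cyclic styrene (2H-chromene class); the chiral ligand selects the alkene face for syn delivery of H2 and so should set C3 as R, with the benzyl and MOM ethers inert.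

Step 9
Reactants: 14 (3R)-7-(benzyloxy)-5-methoxy-3-[4-methoxy-2-(methoxymethoxy)phenyl]chromane
Product: 15 (3R)-5-methoxy-3-[4-methoxy-2-(methoxymethoxy)phenyl]chroman-7-ol
Conditions: H2 (1 atm), 10% Pd/C, EtOAc/MeOH, rt
Reagents that add atoms: none
Why: Hydrogenolysis of the benzyl aryl ether; the stereocentre, the MOM acetal and the non-benzylic C2–O1 bond should be untouched.

Step 10
Reactants: 15 (3R)-5-methoxy-3-[4-methoxy-2-(methoxymethoxy)phenyl]chroman-7-ol
Product: 17 (3R)-5-methoxy-3-[4-methoxy-2-(methoxymethoxy)-3-(3-methylbut-2-en-1-yl)phenyl]chroman-7-ol, via dilithio species 16 (not isolated)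
Conditions: n-BuLi (2.3 equiv), TMEDA, THF, −20 → 0 °C; then CuBr·SMe2 (10 mol %), prenyl bromide (1.1 equiv), −78 → 0 °C; H2O
Reagents that add atoms: prenyl bromide (1-bromo-3-methylbut-2-ene), CC(C)=CCBr
Why: Directed ortho-metalation: after deprotonation of the phenol, the second equivalent of n-BuLi should remove the C3' proton, the only ring C–H flanked by two coordinating oxygen groups on a ring not deactivated as a phenoxide, and the aryllithium is allylated at the primary carbon of prenyl bromide under copper catalysis; the C3–H is not acidic under these conditions.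

Step 11
Reactants: 17 (3R)-5-methoxy-3-[4-methoxy-2-(methoxymethoxy)-3-(3-methylbut-2-en-1-yl)phenyl]chroman-7-ol
Product: 18 (3R)-3-[2-hydroxy-4-methoxy-3-(3-methylbut-2-en-1-yl)phenyl]-5-methoxychroman-7-ol
Conditions: p-TsOH·H2O (0.2 equiv), MeOH, 40 °C
Reagents that add atoms: none
Why: Acid-catalysed transacetalisation of the aryl MOM ether in methanol (the CH2OMe unit leaves as dimethoxymethane), mild enough that the prenyl group and the stereocentre should survive.

## Compound list

1 | 4,6-dihydroxy-1-benzofuran-3(2H)-one | O=C1COc2cc(O)cc(O)c12 | starting material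
2 | 6-(benzyloxy)-4-hydroxy-1-benzofuran-3(2H)-one | O=C1COc2cc(OCc3ccccc3)cc(O)c12 | intermediate
3 | 6-(benzyloxy)-4-methoxy-1-benzofuran-3(2H)-one | O=C1COc2cc(OCc3ccccc3)cc(OC)c12 | intermediate
4 | rac-6-(benzyloxy)-4-methoxy-2,3-dihydro-1-benzofuran-3-ol | OC1COc2cc(OCc3ccccc3)cc(OC)c12 | intermediate (not isolated)
5 | 6-(benzyloxy)-4-methoxy-1-benzofuran | COc1cc(OCc2ccccc2)cc2occc12 | intermediate
6 | 2-hydroxy-4-methoxybenzonitrile | N#Cc1ccc(OC)cc1O | starting material
7 | 4-methoxy-2-(methoxymethoxy)benzonitrile | COCOc1cc(OC)ccc1C#N | intermediate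
8 | lithium N,N'-bis(trimethylsilyl)-4-methoxy-2-(methoxymethoxy)benzamidinate | COCOc1cc(OC)ccc1C(=N[Si](C)(C)C)N([Li])[Si](C)(C)C | intermediate (not isolated)
9 | 4-methoxy-2-(methoxymethoxy)benzamidinium chloride | COCOc1cc(OC)ccc1C(N)=[NH2+].[Cl-] | intermediate
10 | 3-chloro-3-[4-methoxy-2-(methoxymethoxy)phenyl]-3H-diazirine | COCOc1cc(OC)ccc1C1(Cl)N=N1 | intermediate
11 | 4-(benzyloxy)-1-chloro-6-methoxy-1-[4-methoxy-2-(methoxymethoxy)phenyl]-1a,6b-dihydro-1H-cyclopropa[b][1]benzofuran (racemic, cis-fused, endo/exo-Cl mixture) | COc1cc(OCc3ccccc3)cc2OC4C(c12)C4(Cl)c1ccc(OC)cc1OCOC | intermediate (not isolated)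
12 | 7-(benzyloxy)-5-methoxy-3-[4-methoxy-2-(methoxymethoxy)phenyl]chromenylium chloride | COc1cc(OCc3ccccc3)cc2[o+]cc(-c4ccc(OC)cc4OCOC)cc12.[Cl-] | intermediate (not isolated)
13 | 7-(benzyloxy)-5-methoxy-3-[4-methoxy-2-(methoxymethoxy)phenyl]-2H-chromene | COc1cc(OCc3ccccc3)cc2OCC(c4ccc(OC)cc4OCOC)=Cc12 | intermediate
14 | (3R)-7-(benzyloxy)-5-methoxy-3-[4-methoxy-2-(methoxymethoxy)phenyl]chromane | COc1cc(OCc3ccccc3)cc2c1C[C@H](c1ccc(OC)cc1OCOC)CO2 | intermediate
15 | (3R)-5-methoxy-3-[4-methoxy-2-(methoxymethoxy)phenyl]chroman-7-ol | COc1cc(O)cc2c1C[C@H](c1ccc(OC)cc1OCOC)CO2 | intermediate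
16 | lithium (3R)-3-[3-lithio-4-methoxy-2-(methoxymethoxy)phenyl]-5-methoxychroman-7-olate | COc1cc(O[Li])cc2c1C[C@H](c1ccc(OC)c([Li])c1OCOC)CO2 | intermediate (not isolated)
17 | (3R)-5-methoxy-3-[4-methoxy-2-(methoxymethoxy)-3-(3-methylbut-2-en-1-yl)phenyl]chroman-7-ol | COc1cc(O)cc2c1C[C@H](c1ccc(OC)c(CC=C(C)C)c1OCOC)CO2 | intermediate
18 | (3R)-3-[2-hydroxy-4-methoxy-3-(3-methylbut-2-en-1-yl)phenyl]-5-methoxychroman-7-ol | COc1cc(O)cc2c1C[C@H](c1ccc(OC)c(CC=C(C)C)c1O)CO2 | target

## Summary

Total step count: 11. Longest linear sequence: 8 steps (steps 1–3 or 4–6, then 7–11).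

Steps most likely to fail:

1. Step 7 (proposed new method). The carbene may be consumed by insertion into the C–H bonds of its own ortho MOM group or by dimerisation before it reaches the furan double bond. The electron-rich diazirine may also decompose on handling, and hydride may add partly at C4.
Fallback, from 5 back to 13, using the known dihalocarbene ring expansion and a cross-coupling: dibromocarbene (CHBr3, KOt-Bu, −20 °C → rt) should convert 5 into the gem-dibromocyclopropane 4-(benzyloxy)-1,1-dibromo-6-methoxy-1a,6b-dihydro-1H-cyclopropa[b][1]benzofuran F1. On warming in MeCN this should open to 7-(benzyloxy)-3-bromo-5-methoxychromenylium bromide F2, and NaBH4 quench in the same flask should give 7-(benzyloxy)-3-bromo-5-methoxy-2H-chromene F3. The B ring comes from commercial 2-bromo-5-methoxyphenol: MOM protection gives 1-bromo-4-methoxy-2-(methoxymethoxy)benzene F4, and Miyaura borylation (B2pin2, Pd(dppf)Cl2, KOAc) gives 2-[4-methoxy-2-(methoxymethoxy)phenyl]-4,4,5,5-tetramethyl-1,3,2-dioxaborolane F5. Suzuki–Miyaura coupling of F3 with F5 (Pd(dppf)Cl2, K2CO3, dioxane/H2O, 80 °C) should give 13; diazirine 10 is not needed.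

2. Step 8. Conversion or enantioselectivity may be poor because of the ortho-substituted aryl group, and the acidic Ir hydride may isomerise the 2H-chromene or cleave the MOM group.
Fallback, from 13 back to 15, by resolution instead of asymmetric catalysis: H2 over Pd/C should reduce the C3=C4 bond and remove the benzyl ether in one operation to give racemic 5-methoxy-3-[4-methoxy-2-(methoxymethoxy)phenyl]chroman-7-ol F6. Preparative chiral-phase SFC should then separate 15 from its enantiomer (3S)-5-methoxy-3-[4-methoxy-2-(methoxymethoxy)phenyl]chroman-7-ol F7.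

3. Step 10. Metalation of the poorly soluble phenoxide may be sluggish or unselective, and the phenoxide may be O-prenylated or the allyl bromide attacked at its tertiary end.
Fallback, from 15 to 18, by a regiospecific aromatic Claisen rearrangement: silylation (TIPSCl, imidazole) should give (3R)-5-methoxy-3-[4-methoxy-2-(methoxymethoxy)phenyl]-7-[(triisopropylsilyl)oxy]chromane F8. Mild acid (PPTS, MeOH) should remove the MOM group to give 5-methoxy-2-{(3R)-5-methoxy-7-[(triisopropylsilyl)oxy]chroman-3-yl}phenol F9. Pd-catalysed O-allylation with tert-butyl 2-methylbut-3-en-2-yl carbonate (Pd(PPh3)4, THF, 0 °C) should give the 1,1-dimethylallyl ether (3R)-5-methoxy-3-{4-methoxy-2-[(2-methylbut-3-en-2-yl)oxy]phenyl}-7-[(triisopropylsilyl)oxy]chromane F10. Heating (N,N-diethylaniline, 160 °C) should move the allyl unit to the only free ortho position, C3', to give 6-{(3R)-5-methoxy-7-[(triisopropylsilyl)oxy]chroman-3-yl}-3-methoxy-2-(3-methylbut-2-en-1-yl)phenol F11. TBAF (THF, 0 °C) should then give 18.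

Further compounds

F1 | step 7 | 4-(benzyloxy)-1,1-dibromo-6-methoxy-1a,6b-dihydro-1H-cyclopropa[b][1]benzofuran | COc1cc(OCc3ccccc3)cc2OC4C(c12)C4(Br)Br
F2 | step 7 | 7-(benzyloxy)-3-bromo-5-methoxychromenylium bromide | COc1cc(OCc3ccccc3)cc2[o+]cc(Br)cc12.[Br-]
F3 | step 7 | 7-(benzyloxy)-3-bromo-5-methoxy-2H-chromene | COc1cc(OCc2ccccc2)cc2OCC(Br)=Cc12
F4 | step 7 | 1-bromo-4-methoxy-2-(methoxymethoxy)benzene | COCOc1cc(OC)ccc1Br
F5 | step 7 | 2-[4-methoxy-2-(methoxymethoxy)phenyl]-4,4,5,5-tetramethyl-1,3,2-dioxaborolane | COCOc1cc(OC)ccc1B1OC(C)(C)C(C)(C)O1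
F6 | step 8 | rac-5-methoxy-3-[4-methoxy-2-(methoxymethoxy)phenyl]chroman-7-ol | COc1cc(O)cc2c1CC(c1ccc(OC)cc1OCOC)CO2
F7 | step 8 | (3S)-5-methoxy-3-[4-methoxy-2-(methoxymethoxy)phenyl]chroman-7-ol | COc1cc(O)cc2c1C[C@@H](c1ccc(OC)cc1OCOC)CO2
F8 | step 10 | (3R)-5-methoxy-3-[4-methoxy-2-(methoxymethoxy)phenyl]-7-[(triisopropylsilyl)oxy]chromane | COc1cc(O[Si](C(C)C)(C(C)C)C(C)C)cc2c1C[C@H](c1ccc(OC)cc1OCOC)CO2
F9 | step 10 | 5-methoxy-2-{(3R)-5-methoxy-7-[(triisopropylsilyl)oxy]chroman-3-yl}phenol | COc1cc(O[Si](C(C)C)(C(C)C)C(C)C)cc2c1C[C@H](c1ccc(OC)cc1O)CO2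
F10 | step 10 | (3R)-5-methoxy-3-{4-methoxy-2-[(2-methylbut-3-en-2-yl)oxy]phenyl}-7-[(triisopropylsilyl)oxy]chromane | COc1cc(O[Si](C(C)C)(C(C)C)C(C)C)cc2c1C[C@H](c1ccc(OC)cc1OC(C)(C)C=C)CO2
F11 | step 10 | 6-{(3R)-5-methoxy-7-[(triisopropylsilyl)oxy]chroman-3-yl}-3-methoxy-2-(3-methylbut-2-en-1-yl)phenol | COc1cc(O[Si](C(C)C)(C(C)C)C(C)C)cc2c1C[C@H](c1ccc(OC)c(CC=C(C)C)c1O)CO2
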